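Substrate, dormant form and product together read what was charged: Thursday's last reading sums to 100.5%, so within the scatter what leaves the substrate lands in one of the two others.

all flasks: substrate 0.033 M
- Sunday's: enzyme 3.3 µM; the very flask that is asked about, followed so far
- Thursday's: enzyme 2.2 µM; run made earlier
- flask: enzyme 3.3 µM; time 2.0 min

| run | time / s | dormant form / % | product / % | substrate / % |
|---|---|---|---|---|
| Sunday's | 10.0 | 5.4 | 7.9 | 85.1 |
| Thursday's | 10.0 | 5.3 | 5.0 | 88.4 |
| Thursday's | 15.0 | 8.3 | 8.3 | 83.0 |
| Thursday's | 25.0 | 13.3 | 13.3 | 74.5 |
| Thursday's | 40.0 | 17.0 | 20.5 | 61.3 |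
| Thursday's | 60.0 | 23.2 | 27.8 | 49.2 |
| Thursday's | 80.0 | 27.0 | 33.9 | 39.6 |

(scatter of a reading: 0.5 percentage points)

- the dormant form in the flask at 2.0 min, as a percentage of the substrate charged
- the product in the flask at 2.0 min, as a percentage of the substrate charged
- the substrate in the flask at 2.0 min, as a percentage of the substrate charged

- the numbers in the tables scatter by 0.5 percentage points (one standard deviation)

Sunday's flask and Thursday's look nearly the same and differ in their enzyme. At 10.0 s the dormant form reads 5.4% and 5.3%, so enzyme does not show in that branch, while the product ratio reads 1.58 against an enzyme ratio of 1.50. Thursday's readings from 40.0 s to 80.0 s give 0.00664 s⁻¹ of product per unit c(substrate), and scaling by enzyme gives 0.00996 s⁻¹ for Sunday's flask. This is its drain constant, the pseudo-first-order constant of product formation: product gained per time per unit c(substrate). Thursday's substrate, taken as first order down to 39.6%, leaves a net leak into the dormant form of 0.00494 s⁻¹, which I hold equal in both flasks. On this reckoning 66.8% of the lost substrate goes to product in Sunday's flask and 57.3% in Thursday's. For Sunday's flask at 2.0 min I reckon 16.7% substrate, 55.7% product and 27.6% dormant form.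

The forecast, holding that “Product scales with enzyme”, gives 19% substrate, above my figure, with 54.5% product and 26.5% dormant form.

The flask gives 19.7% substrate, 55.3% product and 25.0% dormant form.

    substrate + enzyme → product + enzyme, rate k1*[substrate]^1.5*[enzyme]/(1 + ([substrate]/Kh1)^1.5) (23.6 mM, k = 39000 M⁻¹·⁵ s⁻¹)
    2 substrate → homo dimer (k = 8.10 × 10⁻⁵ M⁻¹ s⁻¹)
    substrate ⇌ dormant form (K = 1.30, k = 0.00641 s⁻¹)

The flask at 2.0 min is not at rest: 44.7% of the charge is still substrate or dormant form, and enzyme stands at 100% of its charge. The drain constant gives 18 percentage points of product from 1.00 min to 2.0 min, and the flask made 17 points. For the same charge read at 50 s it gives 36 points from the start, against 34.1% simulated. Moved alone to 5.02 µM, enzyme shifts the dormant form of the flask at 2.0 min by 5 points. Left until 20.0 min, the flask holds 93.4% product, 4.19% dormant form and 2.35% substrate.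

The numbers in the tables are calculated for an exercise; noise was put on by code.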